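## The problem

The target is a caffeic acid trimer. Rings A and B form a 1,2-dihydronaphthalene (C1–C4, C4a, C5–C8, C8a) with carboxyl groups on C2 and C3, hydroxyls on C6 and C7, and ring C on C1. A fourth ring, the catechol ring D, hangs on O3' of ring C through an α-aryloxyacrylic acid, i.e. an enol ether (side-chain carbons Cα and Cβ).

There are two stereocentres, C1 (R) and C2 (S), trans to each other. C2 is α to its own carboxyl and γ to the conjugated C3 carboxyl, so it is epimerisable. In this ring system the trans, pseudo-diaxial arrangement is the stable one, so C2 can be left to follow C1. C1 is doubly benzylic, cannot be corrected later, and is the one centre that needs absolute control.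

The side-chain alkene has the aryloxy oxygen and ring D on opposite sides (E), which puts ring D cis to the carboxyl. This is the less stable geometry of an α-aryloxycinnamate. It has to be made under kinetic control and then kept away from strong acid, light and equilibrating nucleophiles.

Three phenol or catechol units oxidise in base and air, the dihydronaphthalene can aromatise or shift its double bond under base, and neither alkene tolerates hydrogenation. The five phenols are therefore carried as benzyl ethers, cleavable by BCl3 at low temperature, with one orthogonal group on O3'.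

The enabling feature is that ring B is a cyclohexene fused to ring A along C4a–C8a, and that a C4-oxygenated precursor carries a trans-dicarboxylate on C2 and C3. C1–C2–C3–C4 is then the imprint of a fumarate that has added across an o-quinodimethane of ring A, with ring C on one terminus (C1) and an oxygen on the other (C4) that later leaves to give C3=C4.

## Retrosynthesis

**Deprotection (25 ⇐ 24 ⇐ 23).** The last bonds cut are the five benzyl–oxygen bonds of 24 and, before that, the three methyl ester bonds of 23. Saponification is placed first so that no free catechol meets base. The ethers go last with BCl3 and pentamethylbenzene at −78 °C, which touches neither alkene. Methyl ethers would be shorter to install, but their cleavage needs hot Lewis acid or iodosilane, which the E enol ether is unlikely to survive. The forward steps must leave C2 and the alkene geometry alone.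

**Side chain (23 ⇐ 21 + 22; 21 ⇐ 18 + 20).** The Cα=Cβ bond is cut first, giving phosphonate 21 and aldehyde 22. The O3'–Cα bond is cut next, giving phenol 18 and diazophosphonate 20. Condensing an aryloxyacetate would need an ester enolate next to the acidic C2–H and would give the stable Z isomer. Coupling a phenol with a preformed α-haloacrylate has no secure footing. The phosphonate route puts the most acidic C–H of 21 exactly where the anion is wanted, and the trifluoroethyl phosphonate gives the kinetic geometry. This cut removes ring D and the only alkene stereo-element. It asks for O–H insertion to beat other carbenoid pathways and for olefination under kinetic control.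

**Unmasking and ester exchange (18 ⇐ 17 ⇐ 16).** Phenol 18 comes from 17 by loss of the methoxymethyl group. Dimethyl ester 17 comes from the bis(lactyl) ester 16 by methoxide exchange. The exchange removes the spent auxiliaries and, through the C2 dienolate, settles C2 in the trans configuration whatever the cycloaddition delivered.

**C3=C4 (16 ⇐ 14).** The alkene is traced to the C4 alcohol 14 by elimination through mesylate 15. This is a functional-group change only, but it puts an oxygen on C4, which is what the ring-forming step supplies. The forward step needs only the single β-hydrogen on C3.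

**Ring B (14 ⇐ 9 + 12, the key cut).** C1–C2 and C3–C4 are cut together. This gives the chiral fumarate 12 and the (E,E)-dienol 13, which is the ring-opened form of trans-benzocyclobutenol 9. Cutting C1–C2 alone or C4–C4a alone would close the same ring but would need C1 set beforehand in an acyclic molecule. The cycloaddition makes two bonds, the ring and C1 at once, from a strained four-membered ring and a chiral-pool diester. The hydroxyl of 9 is left free rather than silylated, because its hydrogen bond to the fumarate is the organising element in the closest known cases; this also saves two steps. The forward reaction has to give only the (E,E)-dienol and has to discriminate the two faces of that planar diene.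

**Building blocks (9 ⇐ 7 ⇐ 3 + 5; 3 ⇐ 2 ⇐ 1; 5 ⇐ 4; 12 ⇐ 10 + 11; 20 ⇐ 19).**
- 9 is opened at the bond between ring A and the aryl-bearing carbon, giving bromo-epoxide 7 (through aryllithium 8).
- 7 is cut at its C–C bond into benzylic bromide 3 (as sulfonium salt 6) and aldehyde 5.
- 3 comes from commercial alcohol 1 via 2, and 5 from commercial phenol 4.
- 12 is cut at both ester C–O bonds into fumaryl chloride 10 and two molecules of methyl (S)-lactate 11.
- 20 comes from the commercial trifluoroethyl phosphonoacetate 19.

The epoxide and the benzocyclobutenol may be racemic, because their stereocentres vanish in 13.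

## Roads not taken

**Alternative 1:** The cut is C1–C2 alone. In the forward step, base converts the benzhydryl sulfone A2 into the ring C para-quinone methide A3, and the dienolate of the arylidenesuccinate arm adds through C2 to C1 under a chiral ion-pairing or hydrogen-bonding catalyst to give A1.
- Merits: C3=C4 is present from the start, so no oxygen has to be put on C4 and removed; chirality is catalytic; the trans diester forms directly.
- Weak points: the nucleophile is a simple ester dienolate, far less acidic than the malonates, keto esters and thiols for which such in-situ quinone methide additions are established. Bases strong enough to form it invite an uncatalysed racemic pathway and oligomerisation of A3. The step that sets C1 would be the one without a close model. A1 also has its free hydroxyl on O4' while O3' is the oxygen to be functionalised, so a protecting-group swap follows.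
- Comparison: if the asymmetric step worked, this road would be two or three steps shorter after ring closure and would need no stoichiometric auxiliary. In that respect it is better. The chosen plan sets against this a ring closure whose regiochemical, relative and absolute outcome each have a close counterpart, and by-products that are diastereomers and can be removed at 14.

**Alternative 2:** The cut is C4–C4a. In the forward step, strong acid makes ring A of the formylsuccinate A5 attack the formyl group at the position para to a methoxy group, and the carbinol dehydrates to A4.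
- Merits: a robust classical closure with cheap reagents. C3=C4 appears in the same step, which is better than the separate elimination of the chosen plan. The mesylate deactivates ring C so that only ring A cyclises.
- Weak points: C1 and C2 must already exist in A5. C1 is a diarylmethine with two similar electron-rich aryl groups and needs its own asymmetric step on acyclic material, for example conjugate arylation with [Rh(acac)(C2H4)2] and a chiral diene. Hot acid excludes benzyl and acetal protection, so the phenols become methyl ethers and a mesylate. The end game then needs harsh demethylation beside the E enol ether, and mesylate removal by strong base beside the epimerisable C2.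
- Comparison: simpler and more scalable in the ring-forming step itself. The chosen plan offers in return that the stereocentres are made in the ring-forming event, under neutral conditions that allow a protecting-group set with a mild final cleavage.

**Alternative 3:** The cuts are C4a–C8a, C5–C6 and C7–C8. In the forward step the 1,7-diyne A7 and bis(pinacolatoboryl)acetylene A8 cyclotrimerise with a cationic rhodium catalyst such as [Rh(cod)2]BF4 with BINAP to give A6, closing rings A and B together. Oxidation of the two C–B bonds then gives the ring A catechol.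
- Merits: the ring A oxygens arrive as boronates and become free hydroxyls by mild oxidation, with no ether to cleave. For the end game this is better than the chosen plan. The approach is also modular.
- Weak points: A7 is an acyclic enediyne whose C1 is benzylic and propargylic next to the acidic C2–H, so it is open to propargyl–allene isomerisation. Its two stereocentres and its alkene geometry all need separate stereoselective steps. The bulky, electron-poor A8 is a reluctant partner, so self-coupling of A7 and entry of the tether alkene into the metallacycle compete. After oxidation the free catechol must be protected again for the basic side-chain steps.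
- Comparison: best in protecting-group economy for ring A. The chosen plan counters with stereocontrol inside the ring-forming step and with building blocks that are all simple aromatic aldehydes or alcohols.

Key step: step 7

Remarks on the chemistry:
- The side-chain alkene is taken as drawn: aryloxy oxygen and ring D trans (E), ring D cis to the carboxyl.
- The sense of induction of the (S)-lactyl fumarate toward the hydrogen-bonded dienol is assumed by analogy with the aryltetralin lignan series, where (S)-configured auxiliaries of this type are taken to give the C1 configuration needed here. If it proved the reverse, methyl (R)-lactate would be used and nothing else would change.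
- Compounds 7, 8 and 9 are racemic (one enantiomer drawn).

## Route

Step 1
Reactants: 1 [3,4-bis(benzyloxy)phenyl]methanol
Product: 2 [4,5-bis(benzyloxy)-2-bromophenyl]methanol
Conditions: NBS, MeCN, 0 °C → rt, dark
Reagents that add atoms: N-bromosuccinimide, BrN1C(=O)CCC1=O
Why: Electrophilic aromatic bromination; the position para to one benzyloxy group and ortho to the hydroxymethyl group is the most activated unhindered site, as in veratryl-type alcohols, and the polar solvent and darkness suppress benzylic radical bromination.

Step 2
Reactants: 2 [4,5-bis(benzyloxy)-2-bromophenyl]methanol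
Product: 3 1,2-bis(benzyloxy)-4-bromo-5-(bromomethyl)benzene
Conditions: PBr3, CH2Cl2, 0 °C
Reagents that add atoms: phosphorus tribromide, BrP(Br)Br
Why: Conversion of a benzylic alcohol into the bromide through its phosphite ester (SN2); benzyl ethers and the aryl bromide are inert, and the bromide is used without storage.

Step 3
Reactants: 4 4-(benzyloxy)-3-hydroxybenzaldehyde
Product: 5 4-(benzyloxy)-3-(methoxymethoxy)benzaldehyde
Conditions: MOMCl, i-Pr2NEt, CH2Cl2, 0 °C → rt
Reagents that add atoms: chloromethyl methyl ether, COCCl
Why: O-alkylation of the phenol to the methoxymethyl ether; this group marks O3' as the one oxygen that can later be freed by mild acid while the benzyl ethers stay.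

Step 4
Reactants: 3 1,2-bis(benzyloxy)-4-bromo-5-(bromomethyl)benzene; 5 4-(benzyloxy)-3-(methoxymethoxy)benzaldehyde
Product: 7 (±)-trans-2-[4,5-bis(benzyloxy)-2-bromophenyl]-3-[4-(benzyloxy)-3-(methoxymethoxy)phenyl]oxirane, via sulfonium bromide 6 (not isolated)
Conditions: tetrahydrothiophene, MeCN, rt; then 5, KOH, MeCN–H2O, 0 °C → rt
Reagents that add atoms: tetrahydrothiophene, C1CCSC1 (present in 6 only; released again)
Why: Corey–Chaykovsky epoxidation through a benzylic sulfonium ylide; addition of the semi-stabilised ylide is reversible and the anti betaine closes faster, so the trans-epoxide should predominate, and the racemate suffices because both centres are erased in step 7.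

Step 5
Reactants: 7 (±)-trans-2-[4,5-bis(benzyloxy)-2-bromophenyl]-3-[4-(benzyloxy)-3-(methoxymethoxy)phenyl]oxirane
Product: 9 (±)-trans-4,5-bis(benzyloxy)-2-[4-(benzyloxy)-3-(methoxymethoxy)phenyl]-1,2-dihydrobenzocyclobuten-1-ol, via aryllithium 8 (not isolated)
Conditions: n-BuLi, THF, −78 °C; then MgBr2·OEt2, −78 → −20 °C; aq NH4Cl at −20 °C
Reagents that add atoms: n-butyllithium, [Li]CCCC (supplies the lithium of 8 only)
Why: Bromine–lithium exchange outruns attack on the epoxide at −78 °C, and MgBr2 then activates the oxirane for 4-exo closure by the aryl-metal on the carbon bearing ring C (Parham-type cyclisation known for o-bromostyrene oxides and their 2-aryl congeners); backside attack on the trans-epoxide places hydroxyl and aryl trans, and the cold quench keeps the alkoxide from opening.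

Step 6
Reactants: 10 fumaryl chloride; 11 methyl (S)-lactate (2.2 equiv in all)
Product: 12 bis[(2S)-1-methoxy-1-oxopropan-2-yl] fumarate
Conditions: 11 (2.2 equiv), pyridine (2.5 equiv), CH2Cl2, 0 °C → rt
Reagents that add atoms: methyl (S)-lactate (the second equivalent of 11, which acylates the second acid chloride group), C[C@H](O)C(=O)OC
Why: Double acylation of the secondary alcohol by the diacid chloride, each acid chloride group taking up one molecule of 11, so that two lactate units are built into 12; the C–O bond at the lactate stereocentre is not broken, so both centres stay S and the alkene stays E.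

Step 7
Reactants: 9 (±)-trans-4,5-bis(benzyloxy)-2-[4-(benzyloxy)-3-(methoxymethoxy)phenyl]-1,2-dihydrobenzocyclobuten-1-ol; 12 bis[(2S)-1-methoxy-1-oxopropan-2-yl] fumarate
Product: 14 bis[(2S)-1-methoxy-1-oxopropan-2-yl] (1R,2R,3S,4R)-6,7-bis(benzyloxy)-1-[4-(benzyloxy)-3-(methoxymethoxy)phenyl]-4-hydroxy-1,2,3,4-tetrahydronaphthalene-2,3-dicarboxylate, via hydroxy-o-quinodimethane 13 (not isolated)
Conditions: 12 (3 equiv), toluene, 110 °C, argon
Reagents that add atoms: none
Why: At 110 °C the cyclobutene ring of 9 opens by a thermal conrotatory 4π electrocyclic reaction; the hydroxyl group rotates outward as donors do, and because aryl and hydroxyl are trans the aryl group turns outward as well, so only the (E,E)-dienol 13 should form. 13 is trapped by the C2-symmetric fumarate 12 in a suprafacial [4+2] cycloaddition that makes C1–C2 and C3–C4 together and restores the aromaticity of ring A; ring B is thus closed as a six-membered ring by intermolecular Diels–Alder cycloaddition. The closest known reaction type is the thermal opening of trans-2-arylbenzocyclobutenols to α-hydroxy-α'-aryl-o-quinodimethanes and their capture by fumarates of α-hydroxy esters, as applied to aryltetralin lignans. C1 and C4 come out cis because both termini of 13 are E, and C2 and C3 come out trans because the dienophile is a fumarate. The hydrogen bond from the dienol O–H to the carbonyl of the neighbouring ester is expected to hold that ester exo, which places the C2 ester endo and hence cis to ring C. The (S)-lactyl groups leave one face of the fumarate open, and within this hydrogen-bonded arrangement that choice decides which enantiotopic face of the planar dienol is used, so that C1 should form as R. Only this C1 configuration is needed later, since C3 and C4 are flattened in step 8 and C2 is reset in step 9; it is secured by the auxiliary together with the hydrogen bond, and the excess of 12 keeps the cycloaddition ahead of the 1,5-hydrogen shift of 13 to an aldehyde.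

Step 8
Reactants: 14 bis[(2S)-1-methoxy-1-oxopropan-2-yl] (1R,2R,3S,4R)-6,7-bis(benzyloxy)-1-[4-(benzyloxy)-3-(methoxymethoxy)phenyl]-4-hydroxy-1,2,3,4-tetrahydronaphthalene-2,3-dicarboxylate
Product: 16 bis[(2S)-1-methoxy-1-oxopropan-2-yl] (1R,2R)-6,7-bis(benzyloxy)-1-[4-(benzyloxy)-3-(methoxymethoxy)phenyl]-1,2-dihydronaphthalene-2,3-dicarboxylate, via mesylate 15 (not isolated)
Conditions: MsCl, Et3N, CH2Cl2, 0 °C; then DBU, 0 °C → rt
Reagents that add atoms: methanesulfonyl chloride, CS(=O)(=O)Cl (present in 15 only)
Why: Mesylation followed by base-induced β-elimination; the C3–H is α to an ester and C4 is a para-alkoxybenzylic position, so loss of mesylate by an E1cB or ionisation pathway needs no anti-periplanar hydrogen and gives the conjugated C3=C4 bond; any C2 epimerisation by DBU is harmless because step 9 equilibrates that centre.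

Step 9
Reactants: 16 bis[(2S)-1-methoxy-1-oxopropan-2-yl] (1R,2R)-6,7-bis(benzyloxy)-1-[4-(benzyloxy)-3-(methoxymethoxy)phenyl]-1,2-dihydronaphthalene-2,3-dicarboxylate
Product: 17 dimethyl (1R,2S)-6,7-bis(benzyloxy)-1-[4-(benzyloxy)-3-(methoxymethoxy)phenyl]-1,2-dihydronaphthalene-2,3-dicarboxylate
Conditions: NaOMe (0.3 equiv), MeOH–THF, 0 °C → rt, argon
Reagents that add atoms: methanol, CO (solvent; one molecule is taken up at each of the two ester groups)
Why: Methoxide-catalysed transesterification of the activated lactyl esters, with concurrent epimerisation at C2 through the dienolate to the thermodynamically preferred trans (pseudo-diaxial) isomer, which sets C2 as S; C1 is not acidic and keeps its configuration, and air is excluded to avoid aromatisation.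

Step 10
Reactants: 17 dimethyl (1R,2S)-6,7-bis(benzyloxy)-1-[4-(benzyloxy)-3-(methoxymethoxy)phenyl]-1,2-dihydronaphthalene-2,3-dicarboxylate
Product: 18 dimethyl (1R,2S)-6,7-bis(benzyloxy)-1-[4-(benzyloxy)-3-hydroxyphenyl]-1,2-dihydronaphthalene-2,3-dicarboxylate
Conditions: HCl (cat.), MeOH–THF, 40 °C
Reagents that add atoms: none
Why: Acid-catalysed cleavage of the methoxymethyl acetal in methanol; benzyl ethers and methyl esters are stable under these conditions, and the solvent matches the esters.

Step 11
Reactants: 19 methyl 2-[bis(2,2,2-trifluoroethoxy)phosphoryl]acetate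
Product: 20 methyl 2-[bis(2,2,2-trifluoroethoxy)phosphoryl]-2-diazoacetate
Conditions: 4-acetamidobenzenesulfonyl azide, DBU, MeCN, 0 °C → rt
Reagents that add atoms: 4-acetamidobenzenesulfonyl azide, CC(=O)Nc1ccc(cc1)S(=O)(=O)N=[N+]=[N-]
Why: Regitz diazo transfer to the doubly activated methylene of a phosphonoacetate.

Step 12
Reactants: 18 dimethyl (1R,2S)-6,7-bis(benzyloxy)-1-[4-(benzyloxy)-3-hydroxyphenyl]-1,2-dihydronaphthalene-2,3-dicarboxylate; 20 methyl 2-[bis(2,2,2-trifluoroethoxy)phosphoryl]-2-diazoacetate
Product: 21 dimethyl (1R,2S)-6,7-bis(benzyloxy)-1-[4-(benzyloxy)-3-({1-[bis(2,2,2-trifluoroethoxy)phosphoryl]-2-methoxy-2-oxoethyl}oxy)phenyl]-1,2-dihydronaphthalene-2,3-dicarboxylate (both epimers at the phosphonate carbon)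
Conditions: Rh2(OAc)4 (2 mol %), toluene, 80 °C, slow addition of 20
Reagents that add atoms: none
Why: Carbenoid O–H insertion of a diazophosphonoacetate into a phenol catalysed by Rh2(OAc)4; for acceptor/acceptor carbenoids this insertion is faster than cyclopropanation or C–H insertion, and the new centre is left uncontrolled because step 13 removes it.

Step 13
Reactants: 21 dimethyl (1R,2S)-6,7-bis(benzyloxy)-1-[4-(benzyloxy)-3-({1-[bis(2,2,2-trifluoroethoxy)phosphoryl]-2-methoxy-2-oxoethyl}oxy)phenyl]-1,2-dihydronaphthalene-2,3-dicarboxylate; 22 3,4-bis(benzyloxy)benzaldehyde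
Product: 23 dimethyl (1R,2S)-6,7-bis(benzyloxy)-1-[4-(benzyloxy)-3-({(1E)-2-[3,4-bis(benzyloxy)phenyl]-1-(methoxycarbonyl)ethenyl}oxy)phenyl]-1,2-dihydronaphthalene-2,3-dicarboxylate
Conditions: KN(SiMe3)2, 18-crown-6, THF, −78 °C; then 22, −78 °C
Reagents that add atoms: none
Why: Horner–Wadsworth–Emmons olefination in its Still–Gennari form; the electron-poor trifluoroethyl phosphonate makes elimination faster than reversal of the first adduct, so the kinetic alkene with the ester cis to ring D (aryloxy oxygen trans, E) is expected, as with α-halo phosphonates of this type, and the phosphonate C–H is far more acidic than C2–H, so one equivalent of base deprotonates only there.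

Step 14
Reactants: 23 dimethyl (1R,2S)-6,7-bis(benzyloxy)-1-[4-(benzyloxy)-3-({(1E)-2-[3,4-bis(benzyloxy)phenyl]-1-(methoxycarbonyl)ethenyl}oxy)phenyl]-1,2-dihydronaphthalene-2,3-dicarboxylate
Product: 24 (1R,2S)-6,7-bis(benzyloxy)-1-[4-(benzyloxy)-3-({(1E)-2-[3,4-bis(benzyloxy)phenyl]-1-carboxyethenyl}oxy)phenyl]-1,2-dihydronaphthalene-2,3-dicarboxylic acid
Conditions: LiOH, THF–MeOH–H2O, rt, argon; then aq HCl to pH 2
Reagents that add atoms: lithium hydroxide, [Li+].[OH-]
Why: Saponification of the three methyl esters while every phenol is still benzylated, so no catechol is exposed to base; C2 already has the stable trans configuration, and the β-aryl, α-oxy acrylate is a poor Michael acceptor, so the alkene geometry should hold.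

Step 15
Reactants: 24 (1R,2S)-6,7-bis(benzyloxy)-1-[4-(benzyloxy)-3-({(1E)-2-[3,4-bis(benzyloxy)phenyl]-1-carboxyethenyl}oxy)phenyl]-1,2-dihydronaphthalene-2,3-dicarboxylic acid
Product: 25 (1R,2S)-1-[3-{[(1E)-1-carboxy-2-(3,4-dihydroxyphenyl)ethenyl]oxy}-4-hydroxyphenyl]-6,7-dihydroxy-1,2-dihydronaphthalene-2,3-dicarboxylic acid
Conditions: BCl3, C6HMe5, CH2Cl2, −78 °C; then THF–H2O quench at −78 °C
Reagents that add atoms: none
Why: Lewis-acid cleavage of aryl benzyl ethers with pentamethylbenzene as a non-basic benzyl-cation scavenger; the method reduces nothing, and the low temperature is chosen to leave the E enol ether and both stereocentres untouched.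

## Compound list

1 | [3,4-bis(benzyloxy)phenyl]methanol | OCc1ccc(OCc2ccccc2)c(OCc2ccccc2)c1 | starting material
2 | [4,5-bis(benzyloxy)-2-bromophenyl]methanol | OCc1cc(OCc2ccccc2)c(OCc2ccccc2)cc1Br | intermediate
3 | 1,2-bis(benzyloxy)-4-bromo-5-(bromomethyl)benzene | BrCc1cc(OCc2ccccc2)c(OCc2ccccc2)cc1Br | intermediate
4 | 4-(benzyloxy)-3-hydroxybenzaldehyde | O=Cc1ccc(OCc2ccccc2)c(O)c1 | starting material
5 | 4-(benzyloxy)-3-(methoxymethoxy)benzaldehyde | COCOc1cc(C=O)ccc1OCc1ccccc1 | intermediate
6 | 1-[4,5-bis(benzyloxy)-2-bromobenzyl]tetrahydrothiophenium bromide (formed in the flask) | [Br-].Brc1cc(OCc2ccccc2)c(OCc2ccccc2)cc1C[S+]1CCCC1 | intermediate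
7 | (±)-trans-2-[4,5-bis(benzyloxy)-2-bromophenyl]-3-[4-(benzyloxy)-3-(methoxymethoxy)phenyl]oxirane (one enantiomer drawn) | COCOc1cc(ccc1OCc1ccccc1)[C@@H]1O[C@H]1c1cc(OCc2ccccc2)c(OCc2ccccc2)cc1Br | intermediate
8 | (±)-{4,5-bis(benzyloxy)-2-[trans-3-(4-(benzyloxy)-3-(methoxymethoxy)phenyl)oxiran-2-yl]phenyl}lithium (formed in the flask; one enantiomer drawn) | COCOc1cc(ccc1OCc1ccccc1)[C@@H]1O[C@H]1c1cc(OCc2ccccc2)c(OCc2ccccc2)cc1[Li] | intermediate
9 | (±)-trans-4,5-bis(benzyloxy)-2-[4-(benzyloxy)-3-(methoxymethoxy)phenyl]-1,2-dihydrobenzocyclobuten-1-ol (trans-7-aryl-8-hydroxybenzocyclobutene; one enantiomer drawn) | O[C@@H]1[C@@H](c2ccc(OCc3ccccc3)c(OCOC)c2)c2cc(OCc3ccccc3)c(OCc3ccccc3)cc21 | intermediate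
10 | fumaryl chloride | O=C(Cl)/C=C/C(=O)Cl | starting material
11 | methyl (S)-lactate | C[C@H](O)C(=O)OC | starting material
12 | bis[(2S)-1-methoxy-1-oxopropan-2-yl] fumarate | C[C@H](OC(=O)/C=C/C(=O)O[C@@H](C)C(=O)OC)C(=O)OC | intermediate
13 | (E,E)-α-hydroxy-α'-[4-(benzyloxy)-3-(methoxymethoxy)phenyl]-4,5-bis(benzyloxy)-o-quinodimethane (formed in the flask) | O/C=C1\C=C(OCc2ccccc2)C(OCc2ccccc2)=C/C1=C\c1ccc(OCc2ccccc2)c(OCOC)c1 | intermediate
14 | bis[(2S)-1-methoxy-1-oxopropan-2-yl] (1R,2R,3S,4R)-6,7-bis(benzyloxy)-1-[4-(benzyloxy)-3-(methoxymethoxy)phenyl]-4-hydroxy-1,2,3,4-tetrahydronaphthalene-2,3-dicarboxylate | C[C@H](OC(=O)[C@@H]1[C@@H](O)c2cc(OCc3ccccc3)c(OCc3ccccc3)cc2[C@@H](c2ccc(OCc3ccccc3)c(OCOC)c2)[C@H]1C(=O)O[C@@H](C)C(=O)OC)C(=O)OC | intermediate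
15 | 4-O-methanesulfonate of 14 (formed in the flask) | C[C@H](OC(=O)[C@@H]1[C@@H](OS(C)(=O)=O)c2cc(OCc3ccccc3)c(OCc3ccccc3)cc2[C@@H](c2ccc(OCc3ccccc3)c(OCOC)c2)[C@H]1C(=O)O[C@@H](C)C(=O)OC)C(=O)OC | intermediate
16 | bis[(2S)-1-methoxy-1-oxopropan-2-yl] (1R,2R)-6,7-bis(benzyloxy)-1-[4-(benzyloxy)-3-(methoxymethoxy)phenyl]-1,2-dihydronaphthalene-2,3-dicarboxylate (1,2-cis) | C[C@H](OC(=O)C1=Cc2cc(OCc3ccccc3)c(OCc3ccccc3)cc2[C@@H](c2ccc(OCc3ccccc3)c(OCOC)c2)[C@H]1C(=O)O[C@@H](C)C(=O)OC)C(=O)OC | intermediate
17 | dimethyl (1R,2S)-6,7-bis(benzyloxy)-1-[4-(benzyloxy)-3-(methoxymethoxy)phenyl]-1,2-dihydronaphthalene-2,3-dicarboxylate (1,2-trans) | COC(=O)C1=Cc2cc(OCc3ccccc3)c(OCc3ccccc3)cc2[C@@H](c2ccc(OCc3ccccc3)c(OCOC)c2)[C@@H]1C(=O)OC | intermediate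
18 | dimethyl (1R,2S)-6,7-bis(benzyloxy)-1-[4-(benzyloxy)-3-hydroxyphenyl]-1,2-dihydronaphthalene-2,3-dicarboxylate | COC(=O)C1=Cc2cc(OCc3ccccc3)c(OCc3ccccc3)cc2[C@@H](c2ccc(OCc3ccccc3)c(O)c2)[C@@H]1C(=O)OC | intermediate
19 | methyl 2-[bis(2,2,2-trifluoroethoxy)phosphoryl]acetate | COC(=O)CP(=O)(OCC(F)(F)F)OCC(F)(F)F | starting material
20 | methyl 2-[bis(2,2,2-trifluoroethoxy)phosphoryl]-2-diazoacetate | COC(=O)C(=[N+]=[N-])P(=O)(OCC(F)(F)F)OCC(F)(F)F | intermediate
21 | dimethyl (1R,2S)-6,7-bis(benzyloxy)-1-[4-(benzyloxy)-3-({1-[bis(2,2,2-trifluoroethoxy)phosphoryl]-2-methoxy-2-oxoethyl}oxy)phenyl]-1,2-dihydronaphthalene-2,3-dicarboxylate (both epimers at the phosphonate carbon) | COC(=O)C1=Cc2cc(OCc3ccccc3)c(OCc3ccccc3)cc2[C@@H](c2ccc(OCc3ccccc3)c(OC(C(=O)OC)P(=O)(OCC(F)(F)F)OCC(F)(F)F)c2)[C@@H]1C(=O)OC | intermediate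
22 | 3,4-bis(benzyloxy)benzaldehyde | O=Cc1ccc(OCc2ccccc2)c(OCc2ccccc2)c1 | starting material
23 | dimethyl (1R,2S)-6,7-bis(benzyloxy)-1-[4-(benzyloxy)-3-({(1E)-2-[3,4-bis(benzyloxy)phenyl]-1-(methoxycarbonyl)ethenyl}oxy)phenyl]-1,2-dihydronaphthalene-2,3-dicarboxylate | COC(=O)C1=Cc2cc(OCc3ccccc3)c(OCc3ccccc3)cc2[C@@H](c2ccc(OCc3ccccc3)c(O/C(=C/c3ccc(OCc4ccccc4)c(OCc4ccccc4)c3)C(=O)OC)c2)[C@@H]1C(=O)OC | intermediate
24 | (1R,2S)-6,7-bis(benzyloxy)-1-[4-(benzyloxy)-3-({(1E)-2-[3,4-bis(benzyloxy)phenyl]-1-carboxyethenyl}oxy)phenyl]-1,2-dihydronaphthalene-2,3-dicarboxylic acid | OC(=O)C1=Cc2cc(OCc3ccccc3)c(OCc3ccccc3)cc2[C@@H](c2ccc(OCc3ccccc3)c(O/C(=C/c3ccc(OCc4ccccc4)c(OCc4ccccc4)c3)C(=O)O)c2)[C@@H]1C(=O)O | intermediate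
25 | (1R,2S)-1-[3-{[(1E)-1-carboxy-2-(3,4-dihydroxyphenyl)ethenyl]oxy}-4-hydroxyphenyl]-6,7-dihydroxy-1,2-dihydronaphthalene-2,3-dicarboxylic acid | O=C(O)C1=Cc2cc(O)c(O)cc2[C@@H](c2ccc(O)c(O/C(=C/c3ccc(O)c(O)c3)C(=O)O)c2)[C@@H]1C(=O)O | target

## Step count and risks

Total: 15 steps. Longest linear sequence: 12 steps (1 → 2 → 3 → 7 → 9 → 14 → 16 → 17 → 18 → 21 → 23 → 24 → 25; steps 1, 2, 4, 5, 7, 8, 9, 10, 12, 13, 14 and 15).

**Step 7 (key step).** The most likely failure is insufficient discrimination between the two faces of the dienol at 110 °C. Because the configuration at C1 is fixed jointly by which ester sits endo and which fumarate face is open, any leakage in either element lowers the enantiomeric purity at C1. It would show up as diastereomers of 14. Two further losses are possible: the 1,5-hydrogen shift of the dienol to a benzylbenzaldehyde when the dienophile is depleted, and lactonisation of the C4 hydroxyl onto the cis C2 ester during isolation. The fallback changes the controlling element. It sets out from 9 and 10. Fumaryl chloride 10 is esterified with two equivalents of methyl (S)-mandelate to give the fumarate of methyl (S)-mandelate F1, whose phenyl groups shield the alkene face more strongly. Cycloaddition with 9 in toluene at 110 °C gives the bis(mandelyl) adduct F2, which is more likely to crystallise. Mesylation gives the mesylate F3, and DBU gives the bis(mandelyl) dihydronaphthalene diester F4. Methoxide exchange as in step 9 then returns to the route at 17.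

**Step 13.** Kinetic control may be lost. The electron-rich aldehyde adds slowly, and if the adducts revert before they eliminate, the stable Z enol ether is formed. The fallback reaches the geometry photochemically. It sets out from 21. The olefination is carried through whatever its selectivity, and the Z isomer of 23, F5, is irradiated with visible light in the presence of a triplet sensitiser such as fac-Ir(ppy)3. In this energy-transfer isomerisation, known for cinnamates, the isomer with the aryl ring cis to the ester is twisted out of conjugation, accepts energy poorly, and should accumulate. Separation and recycling of F5 return the material to the route at 23.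

**Step 15.** Three processes threaten the last step: incomplete cleavage of five ethers on a poorly soluble triacid at −78 °C, C-benzylation of the electron-rich rings if scavenging lags, and acid-induced isomerisation of the enol ether if the mixture has to be warmed. The fallback reverses the order of the two deprotections. It sets out from 23. The soluble triester is debenzylated with BCl3 and pentamethylbenzene to the pentaphenol trimethyl ester F6, and F6 is saponified last with LiOH under strict exclusion of oxygen. This arrives at 25.

**Step 5.** The magnesium alkoxide may undergo anion-accelerated ring opening on warming, or the Lewis acid may rearrange the electron-rich epoxide (Meinwald rearrangement) before the ring closes. Either lowers the return of the strained alcohol. The fallback makes the ring-opened product the deliberate intermediate and generates the same dienol with light. It sets out from 7. The lithiation and ring closure are run as before, but the alkoxide is allowed to warm so that it opens and is protonated to 4,5-bis(benzyloxy)-2-[4-(benzyloxy)-3-(methoxymethoxy)benzyl]benzaldehyde F7. Irradiation of F7 at about 350 nm in the presence of 12 forms dienol 13 by photoenolisation, a known entry to hydroxy-o-quinodimethanes, and the cycloaddition returns to the route at 14.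

## Further compounds

F1 | step 7 | bis[(1S)-2-methoxy-2-oxo-1-phenylethyl] fumarate | COC(=O)[C@@H](OC(=O)/C=C/C(=O)O[C@H](C(=O)OC)c1ccccc1)c1ccccc1
F2 | step 7 | bis[(1S)-2-methoxy-2-oxo-1-phenylethyl] (1R,2R,3S,4R)-6,7-bis(benzyloxy)-1-[4-(benzyloxy)-3-(methoxymethoxy)phenyl]-4-hydroxy-1,2,3,4-tetrahydronaphthalene-2,3-dicarboxylate | COC(=O)[C@@H](OC(=O)[C@@H]1[C@@H](O)c2cc(OCc3ccccc3)c(OCc3ccccc3)cc2[C@@H](c2ccc(OCc3ccccc3)c(OCOC)c2)[C@H]1C(=O)O[C@H](C(=O)OC)c1ccccc1)c1ccccc1
F3 | step 7 | 4-O-methanesulfonate of F2 | COC(=O)[C@@H](OC(=O)[C@@H]1[C@@H](OS(C)(=O)=O)c2cc(OCc3ccccc3)c(OCc3ccccc3)cc2[C@@H](c2ccc(OCc3ccccc3)c(OCOC)c2)[C@H]1C(=O)O[C@H](C(=O)OC)c1ccccc1)c1ccccc1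
F4 | step 7 | bis[(1S)-2-methoxy-2-oxo-1-phenylethyl] (1R,2R)-6,7-bis(benzyloxy)-1-[4-(benzyloxy)-3-(methoxymethoxy)phenyl]-1,2-dihydronaphthalene-2,3-dicarboxylate | COC(=O)[C@@H](OC(=O)C1=Cc2cc(OCc3ccccc3)c(OCc3ccccc3)cc2[C@@H](c2ccc(OCc3ccccc3)c(OCOC)c2)[C@H]1C(=O)O[C@H](C(=O)OC)c1ccccc1)c1ccccc1
F5 | step 13 | dimethyl (1R,2S)-6,7-bis(benzyloxy)-1-[4-(benzyloxy)-3-({(1Z)-2-[3,4-bis(benzyloxy)phenyl]-1-(methoxycarbonyl)ethenyl}oxy)phenyl]-1,2-dihydronaphthalene-2,3-dicarboxylate | COC(=O)C1=Cc2cc(OCc3ccccc3)c(OCc3ccccc3)cc2[C@@H](c2ccc(OCc3ccccc3)c(O/C(=C\c3ccc(OCc4ccccc4)c(OCc4ccccc4)c3)C(=O)OC)c2)[C@@H]1C(=O)OC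
F6 | step 15 | dimethyl (1R,2S)-1-[3-{[(1E)-2-(3,4-dihydroxyphenyl)-1-(methoxycarbonyl)ethenyl]oxy}-4-hydroxyphenyl]-6,7-dihydroxy-1,2-dihydronaphthalene-2,3-dicarboxylate | COC(=O)C1=Cc2cc(O)c(O)cc2[C@@H](c2ccc(O)c(O/C(=C/c3ccc(O)c(O)c3)C(=O)OC)c2)[C@@H]1C(=O)OC
F7 | step 5 | 4,5-bis(benzyloxy)-2-[4-(benzyloxy)-3-(methoxymethoxy)benzyl]benzaldehyde | O=Cc1cc(OCc2ccccc2)c(OCc2ccccc2)cc1Cc1ccc(OCc2ccccc2)c(OCOC)c1
A1 | alternative 1 | dimethyl (1R,2S)-1-[4-hydroxy-3-(methoxymethoxy)phenyl]-6,7-dimethoxy-1,2-dihydronaphthalene-2,3-dicarboxylate | COC(=O)C1=Cc2cc(OC)c(OC)cc2[C@@H](c3ccc(O)c(OCOC)c3)[C@@H]1C(=O)OC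
A2 | alternative 1 | dimethyl (E)-2-(2-{[4-hydroxy-3-(methoxymethoxy)phenyl](4-methylbenzenesulfonyl)methyl}-4,5-dimethoxybenzylidene)succinate (racemic at the sulfone carbon) | COC(=O)C/C(=C\c1cc(OC)c(OC)cc1C(c1ccc(O)c(OCOC)c1)S(=O)(=O)c1ccc(C)cc1)C(=O)OC
A3 | alternative 1 | dimethyl (E)-2-(4,5-dimethoxy-2-{[3-(methoxymethoxy)-4-oxocyclohexa-2,5-dien-1-ylidene]methyl}benzylidene)succinate (para-quinone methide) | COC(=O)C/C(=C\c1cc(OC)c(OC)cc1C=C1C=CC(=O)C(OCOC)=C1)C(=O)OC
A4 | alternative 2 | dimethyl (1R,2S)-6,7-dimethoxy-1-[4-methoxy-3-(methanesulfonyloxy)phenyl]-1,2-dihydronaphthalene-2,3-dicarboxylate | COC(=O)C1=Cc2cc(OC)c(OC)cc2[C@@H](c3ccc(OC)c(OS(C)(=O)=O)c3)[C@@H]1C(=O)OC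
A5 | alternative 2 | dimethyl 2-{(3,4-dimethoxyphenyl)[4-methoxy-3-(methanesulfonyloxy)phenyl]methyl}-3-formylsuccinate (diarylmethine and C2 centres as required for A4; formyl-bearing carbon unspecified) | COC(=O)C(C=O)[C@@H](C(=O)OC)[C@@H](c1ccc(OC)c(OC)c1)c1ccc(OC)c(OS(C)(=O)=O)c1
A6 | alternative 3 | dimethyl (1R,2S)-1-[4-methoxy-3-(methoxymethoxy)phenyl]-6,7-bis(4,4,5,5-tetramethyl-1,3,2-dioxaborolan-2-yl)-1,2-dihydronaphthalene-2,3-dicarboxylate | COC(=O)C1=Cc2cc(B3OC(C)(C)C(C)(C)O3)c(B4OC(C)(C)C(C)(C)O4)cc2[C@@H](c5ccc(OC)c(OCOC)c5)[C@@H]1C(=O)OC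
A7 | alternative 3 | dimethyl (E)-2-{1-[4-methoxy-3-(methoxymethoxy)phenyl]prop-2-yn-1-yl}-3-(prop-2-yn-1-ylidene)succinate (1,7-diyne with the C1 and C2 centres as required for A6) | C#C[C@@H](c1ccc(OC)c(OCOC)c1)[C@H](C(=O)OC)/C(C(=O)OC)=C\C#C
A8 | alternative 3 | bis(pinacolatoboryl)acetylene | CC1(C)OB(C#CB2OC(C)(C)C(C)(C)O2)OC1(C)C
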